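The earlier runs and the new flask come from a simulation for substances that don't exist.

You cannot integrate these flasks yet: the readings give product, while the rate law counts what has reacted, and the two differ by an unknown share.

| flask | substrate | coupling partner | remark | time |
|---|---|---|---|---|
| green | 21 mM | 34.2 mM | run made earlier |  |
| spring | 19 mM | 34.2 mM |  | 3.0 h |
| dawn | 60 mM | 8.00 mM |  | 3.0 h |

green run (percent of the substrate charged): time / min: product / % = 8.00: 19.4; 15.0: 33.3; 25.0: 46.6; 40.0: 58.7; 60.0: 69.0; 120: 81.6

(standard deviation of a reading: 0.3 percentage points)

1. the flask that ends with the higher amount of product, in percent of the substrate charged, or "neither" when 2 percentage points or less lies between them (spring / dawn / neither)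
2. final product, as a percentage of the substrate charged, in spring
3. final product, as a percentage of the substrate charged, in dawn

- the numbers in the tables scatter with a standard deviation of 0.3 percentage points

1. Take one coupling partner per substrate and a second-order rate. Let u be the fraction of substrate charged that has reacted, and c the substrate charge over the partner charge. Let E be the partner fraction left over the substrate fraction left. Integrating gives ln E growing with time multiplied by the charge gap, partner minus substrate. So u = (E − 1)/(E − c).

2. Write the yield as s·u, with s the share of reacted substrate that becomes product. Ask what must be known well. In dawn the gap is −52.0 mM, so E is small and u tends to the partner charge over the substrate charge, 0.133. The coupling partner is the limiting reagent there, the rate constant barely enters, and a point of error in s moves dawn by 0.133 of a point. Spring charges more partner than substrate, so its u climbs towards 1. There a point of error in s moves the yield by close to a point, and the rate constant enters too.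

3. Now read s. Green's 120 min is twice 60.0 min, so E at the later reading must be the square of E at the earlier one. At a product fraction p, E = (s − c·p)/(s − p). Solve this with both readings for the selectivity, the share of reacted substrate that becomes product: s = 88.4%. It is a reading and carries the scatter. E at 60.0 min is then 2.37.

4. Scale ln E by gap and time. Spring has E = 19.8, so u = 97.7% and the yield is 86.4%. Halving the rate constant would cost spring 8.1 points. Dawn has E = 3.68 × 10⁻⁵, so u = 13.3% and the yield is 11.8%.

5. The forecast also puts spring higher but differs from this reckoning in both yields, with 89.5% and 6.7%, since “the exact match favours 2:1”. The flasks give spring higher, with 86.4% in spring and 11.8% in dawn.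

    intermediate → product (k = 0.0160 s⁻¹)
    intermediate → decomposed reagent (k = 0.00210 s⁻¹)
    substrate + coupling partner ⇌ intermediate (K = 4.00 L mol⁻¹, k = 0.0250 L mol⁻¹ s⁻¹)

In dawn, intermediate goes to product 7.6 times as fast as to decomposed reagent at 0.178 h, and 7.6 times as fast at 3.00 h. Dawn ends with 11.8% product, 1.55% decomposed reagent and 0% coupling partner. Multiply its conversion, 13.3%, by s: that gives 11.8%. A neighbour of dawn charged with 15 mM of substrate reckons to 40.7%, and its simulated yield is 40.9%.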